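**Retrosynthetic overview**
- The target, (3S,5S)-1-(3,4-dimethoxyphenyl)-5-hydroxydecan-3-yl acetate (an anti-1,3-diol 3-monoacetate), is reached by late removal of a silyl group from O5; the acetate is already in place and is never exposed to base.
- Key disconnection C2–C3: a nickel-catalysed stereoconvergent sp3–sp3 Negishi coupling of a 1-bromoalkyl acetate (β-silyloxy aldehyde + acetyl bromide) with a 2-arylethylzinc bromide; it sets C3 and installs the acetate regiospecifically.
- Aldehyde half (C3–C10): hexanal + ethyl diazoacetate → β-keto ester → Ru-BINAP hydrogenation (sets C5) → silyl ether → partial reduction.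
- Zinc half (aryl, C1–C2): catechol → veratrole → Friedel–Crafts bromoacetylation → ionic hydrogenation → zinc insertion.
- No ring is formed; the only ring (the arene) is bought as catechol.

Assumption: the decane chain is numbered C1 (benzylic CH2) to C10; methyl iodide, acetyl bromide and TBSCl are treated as reagents.

**Step 1**
Reactants: 1 catechol
Product: 2 veratrole (1,2-dimethoxybenzene)
Conditions: MeI (2.5 equiv), K2CO3 (2.5 equiv), acetone, reflux, N2, 16 h
Reagents that add atoms: methyl iodide, CI
Why: Double Williamson O-methylation of the two phenols proceeds cleanly with a mild base.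

**Step 2**
Reactants: 2 veratrole; 3 bromoacetyl bromide
Product: 4 2-bromo-1-(3,4-dimethoxyphenyl)ethan-1-one
Conditions: AlCl3 (1.2 equiv), CH2Cl2, 0 °C, 2 h; ice/HCl quench
Reagents that add atoms: none
Why: Friedel–Crafts acylation of veratrole occurs para to one methoxy group (C4), the only unhindered activated position.

**Step 3**
Reactants: 4 2-bromo-1-(3,4-dimethoxyphenyl)ethan-1-one
Product: 5 4-(2-bromoethyl)-1,2-dimethoxybenzene
Conditions: Et3SiH (2.5 equiv), TFA, rt → 45 °C, 6 h
Reagents that add atoms: none
Why: Ionic hydrogenation reduces the electron-rich aryl ketone to CH2 through the benzylic cation while the primary C–Br bond is untouched.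

**Step 4**
Reactants: 6 hexanal; 7 ethyl diazoacetate
Product: 8 ethyl 3-oxooctanoate
Conditions: SnCl2 (10 mol%), CH2Cl2, rt, 3 h
Reagents that add atoms: none
Why: Roskamp homologation, in which the Lewis-acid-activated aldehyde adds the diazo ester and a 1,2-hydride shift with loss of N2 gives the β-keto ester.

**Step 5**
Reactants: 8 ethyl 3-oxooctanoate
Product: 9 ethyl (S)-3-hydroxyoctanoate
Conditions: H2 (50 bar), RuCl2[(S)-BINAP] (0.2 mol%), EtOH, 60 °C, 24 h
Reagents that add atoms: none
Why: Noyori asymmetric hydrogenation of the chelated β-keto ester; (S)-BINAP–Ru gives the (S)-carbinol (same sense as (R)-BINAP → (R)-3-hydroxybutanoate), which sets C5 of the target.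

**Step 6**
Reactants: 9 ethyl (S)-3-hydroxyoctanoate
Product: 10 ethyl (S)-3-[(tert-butyldimethylsilyl)oxy]octanoate
Conditions: TBSCl (1.3 equiv), imidazole (2.5 equiv), DMF, rt, 12 h
Reagents that add atoms: tert-butyldimethylsilyl chloride, CC(C)(C)[Si](C)(C)Cl
Why: Standard imidazole-mediated silylation of a secondary alcohol; the stereocentre is not touched.

**Step 7**
Reactants: 10 ethyl (S)-3-[(tert-butyldimethylsilyl)oxy]octanoate
Product: 11 (S)-3-[(tert-butyldimethylsilyl)oxy]octanal
Conditions: DIBAL-H (1.1 equiv), CH2Cl2, −78 °C, 1 h; MeOH, then aq. Rochelle salt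
Reagents that add atoms: none
Why: Partial ester reduction with DIBAL-H, where the tetrahedral aluminium hemiacetal is stable at −78 °C and releases the aldehyde only on work-up.

**Step 8**
Reactants: 11 (S)-3-[(tert-butyldimethylsilyl)oxy]octanal; 5 4-(2-bromoethyl)-1,2-dimethoxybenzene
Product: 14 (3S,5S)-5-[(tert-butyldimethylsilyl)oxy]-1-(3,4-dimethoxyphenyl)decan-3-yl acetate, via 1-bromoalkyl acetate 12 (not isolated), via arylethylzinc bromide 13 (not isolated)
Conditions: (i) 11, AcBr (1.05 equiv, freshly distilled), CH2Cl2, −20 → 0 °C, then volatiles removed; (ii) 5 (1.5 equiv), Zn dust, I2 (5 mol%), DMA, 70 °C; (iii) NiBr2·glyme (10 mol%), (S,S)-i-Pr-PyBox (13 mol%), THF/DMA, −10 → 0 °C, 24 h; SiO2 chromatography removes the minor C3 epimer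
Reagents that add atoms: acetyl bromide, CC(=O)Br; zinc, [Zn] (held only in intermediate 13)
Why: Proposed new method: a Ni/PyBox-catalysed stereoconvergent Negishi sp3–sp3 coupling in which the Ni(I)–alkyl formed from 13 abstracts bromine from either C1 epimer of 12 to give one planar α-acetoxyalkyl radical, which is captured by the chiral Ni(II)–alkyl complex (acetate carbonyl chelating) and reductively eliminated from Ni(III), forming C2–C3 and setting C3 as S under catalyst control (the remote C5 centre only modulates the dr; the ligand antipode that gives 3S is to be confirmed on a model aldehyde), so the 1,3-anti monoacetate arises directly; closest known reaction type: nickel-catalysed enantioconvergent Negishi alkyl–alkyl couplings of racemic α-heteroatom-substituted secondary alkyl halides and the NiH-mediated coupling of racemic 1-bromoalkyl esters with olefins, neither shown for an alkylzinc with a 1-bromoalkyl acetate carrying a β-silyloxy stereocentre.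

**Step 9**
Reactants: 14 (3S,5S)-5-[(tert-butyldimethylsilyl)oxy]-1-(3,4-dimethoxyphenyl)decan-3-yl acetate
Product: 15 (3S,5S)-1-(3,4-dimethoxyphenyl)-5-hydroxydecan-3-yl acetate
Conditions: HF·pyridine, pyridine, THF, 0 °C → rt, 12 h
Reagents that add atoms: none
Why: Fluoride-mediated desilylation under buffered, mildly acidic conditions frees the C5 hydroxyl without the base-promoted 1,3-acetyl migration and without touching either stereocentre.

**Compound list**
1 | catechol (benzene-1,2-diol) | Oc1ccccc1O | starting material
2 | veratrole (1,2-dimethoxybenzene) | COc1ccccc1OC | intermediate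
3 | bromoacetyl bromide | BrCC(Br)=O | starting material
4 | 2-bromo-1-(3,4-dimethoxyphenyl)ethan-1-one | COc1ccc(C(=O)CBr)cc1OC | intermediate
5 | 4-(2-bromoethyl)-1,2-dimethoxybenzene | COc1ccc(CCBr)cc1OC | intermediate
6 | hexanal | CCCCCC=O | starting material
7 | ethyl diazoacetate | CCOC(=O)C=[N+]=[N-] | starting material
8 | ethyl 3-oxooctanoate | CCCCCC(=O)CC(=O)OCC | intermediate
9 | ethyl (S)-3-hydroxyoctanoate | CCCCC[C@H](O)CC(=O)OCC | intermediate
10 | ethyl (S)-3-[(tert-butyldimethylsilyl)oxy]octanoate | CCCCC[C@H](O[Si](C)(C)C(C)(C)C)CC(=O)OCC | intermediate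
11 | (S)-3-[(tert-butyldimethylsilyl)oxy]octanal | CCCCC[C@H](O[Si](C)(C)C(C)(C)C)CC=O | intermediate
12 | (3S)-1-bromo-3-[(tert-butyldimethylsilyl)oxy]octyl acetate (both C1 epimers) | CCCCC[C@H](O[Si](C)(C)C(C)(C)C)CC(Br)OC(C)=O | intermediate
13 | [2-(3,4-dimethoxyphenyl)ethyl]zinc bromide | COc1ccc(CC[Zn]Br)cc1OC | intermediate
14 | (3S,5S)-5-[(tert-butyldimethylsilyl)oxy]-1-(3,4-dimethoxyphenyl)decan-3-yl acetate | CCCCC[C@H](O[Si](C)(C)C(C)(C)C)C[C@H](CCc1ccc(OC)c(OC)c1)OC(C)=O | intermediate
15 | (3S,5S)-1-(3,4-dimethoxyphenyl)-5-hydroxydecan-3-yl acetate | CCCCC[C@H](O)C[C@H](CCc1ccc(OC)c(OC)c1)OC(C)=O | target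

**Step count**
Total step count: 9. Longest linear sequence: 6 (steps 4–9, hexanal to 15); the arene branch (steps 1–3) joins at step 8.

**Steps most likely to fail**

Step 8 (the proposed new coupling). The risks are acylative cleavage of the silyl ether by acetyl bromide, an uncatalysed non-selective alkylation of 12 by 13 through an acyloxycarbenium ion, and a mismatched catalyst/C5 pairing that lowers the dr. The fallback uses known chemistry, sets out from 5 and 11 and comes back to the route at 14. Bromide 5 is converted with magnesium in THF into [2-(3,4-dimethoxyphenyl)ethyl]magnesium bromide F5. Transmetalation with ZnCl2 (0.5 equiv) and precipitation of the magnesium halides with 1,4-dioxane gives bis[2-(3,4-dimethoxyphenyl)ethyl]zinc F6. This adds to aldehyde 11 in toluene at −20 °C with Ti(OiPr)4 and 8 mol% (1R,2R)-1,2-bis(trifluoromethanesulfonamido)cyclohexane (catalyst-controlled si-face addition) to give (3S,5S)-5-[(tert-butyldimethylsilyl)oxy]-1-(3,4-dimethoxyphenyl)decan-3-ol F7. Acetylation with Ac2O, DMAP and pyridine gives 14.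

Step 3 (ionic hydrogenation of the α-bromo ketone). The risks are Friedel–Crafts-type dimerisation through the electron-rich benzylic cation and partial loss or exchange of the bromide. The fallback sets out from 2 and comes back at 5, replacing steps 2 and 3. NBS in MeCN brominates 2 para to a methoxy group to give 4-bromo-1,2-dimethoxybenzene F1. Magnesium in THF turns it into (3,4-dimethoxyphenyl)magnesium bromide F2, which opens ethylene oxide (C1CO1) at 0 °C to give 2-(3,4-dimethoxyphenyl)ethan-1-ol F3. Appel bromination (CBr4, PPh3, CH2Cl2) then gives 5.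

Step 7 (partial reduction to the β-silyloxy aldehyde). The risks are over-reduction to the primary alcohol and β-elimination of silanol from 11 during work-up. The fallback sets out from 10 and comes back at 11. Ester 10 is reduced completely with LiBH4 in THF to (S)-3-[(tert-butyldimethylsilyl)oxy]octan-1-ol F4, which is oxidised under Parikh–Doering conditions (SO3·pyridine, DMSO, i-Pr2NEt, 0 °C) to 11.

**Further compounds**
F1 | step 3 | 4-bromo-1,2-dimethoxybenzene | COc1ccc(Br)cc1OC
F2 | step 3 | (3,4-dimethoxyphenyl)magnesium bromide | COc1ccc([Mg]Br)cc1OC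
F3 | step 3 | 2-(3,4-dimethoxyphenyl)ethan-1-ol | COc1ccc(CCO)cc1OC
F4 | step 7 | (S)-3-[(tert-butyldimethylsilyl)oxy]octan-1-ol | CCCCC[C@H](O[Si](C)(C)C(C)(C)C)CCO
F5 | step 8 | [2-(3,4-dimethoxyphenyl)ethyl]magnesium bromide | COc1ccc(CC[Mg]Br)cc1OC
F6 | step 8 | bis[2-(3,4-dimethoxyphenyl)ethyl]zinc | COc1ccc(CC[Zn]CCc2ccc(OC)c(OC)c2)cc1OC
F7 | step 8 | (3S,5S)-5-[(tert-butyldimethylsilyl)oxy]-1-(3,4-dimethoxyphenyl)decan-3-ol | CCCCC[C@H](O[Si](C)(C)C(C)(C)C)C[C@H](CCc1ccc(OC)c(OC)c1)O
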